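**Retrosynthetic overview**

1. Lehualide C is cut at C3'–C4' of the side chain into an E alkenyl bromide (γ-pyranone–C1'H2–C2'H=C3'(CH3)Br) and S-(9-bromononyl) thioacetate. The two are joined in the last step by a nickel-catalysed reductive coupling of two electrophilic carbons, with no protecting groups.
2. Enabling feature: the E trisubstituted C2'=C3' alkene is kept out of conjugation with the γ-pyranone ring (O1, C2–C6) by C1'H2 and carries its methyl on C3'. C3' can therefore hold a bromide of fixed geometry (from syn hydrozirconation of a methyl alkyne), and C4' is an unbranched primary carbon that gives a clean radical.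
3. The γ-pyranone, the only ring, is made before the key step: β-keto ester dianion aldol with (E)-4-bromopent-3-enal, oxidation to the 3,5-dioxo ester, lactonisation (O1–C2) to the 4-hydroxy-2-pyranone, then O-methylation at the lactone carbonyl oxygen.
4. The sulfur tail comes from 9-bromononan-1-ol by Mitsunobu thioacetylation.

Key step: step 9

Remark: side-chain carbons are counted C1' to C12' from the ring-bound CH2. The acyclic precursors of the pyranone are carried as stereoisomer mixtures, since each of their sp3 stereocentres is erased when the ring is formed.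

**Route**

Step 1
Reactants: 1 methyl methoxyacetate; 2 propanoyl chloride
Product: 4 methyl 2-methoxy-3-oxopentanoate (racemic), via lithium enolate of methyl methoxyacetate 3 (not isolated)
Conditions: LiN(i-Pr)2 (2.05 equiv), 1 (2.0 equiv), THF, −78 °C; then 2 (1.0 equiv), −78 °C; 1 M HCl
Reagents that add atoms: none
Why: Crossed Claisen condensation in which the preformed ester enolate 3 is C-acylated by the acid chloride at low temperature, the second equivalent of enolate deprotonating the more acidic β-keto ester as it forms so that double acylation should be suppressed.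

Step 2
Reactants: 5 pent-3-yn-1-ol
Product: 7 (3E)-4-bromopent-3-en-1-ol, via alkenylzirconocene alkoxide 6 (not isolated)
Conditions: (C5H5)2Zr(H)Cl (2.5 equiv), THF, 25 to 40 °C; then NBS, 0 °C
Reagents that add atoms: N-bromosuccinimide, O=C1CCC(=O)N1Br
Why: Hydrozirconation–bromodezirconation in which the first equivalent of hydride converts the hydroxyl into a zirconium alkoxide, syn addition of Zr–H under equilibrating conditions (excess hydride, mild warming) should place zirconium on the less hindered methyl-bearing carbon, and NBS cleaves the C–Zr bond with retention, so that H and Br end up cis and the E bromide results.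

Step 3
Reactants: 7 (3E)-4-bromopent-3-en-1-ol
Product: 8 (3E)-4-bromopent-3-enal
Conditions: Dess–Martin periodinane (1.2 equiv), CH2Cl2, 0 °C; aq NaHCO3/Na2S2O3 work-up; used at once without chromatography
Reagents that add atoms: none
Why: Dess–Martin oxidation of a primary alcohol under mild, nearly neutral conditions should give the β,γ-unsaturated aldehyde without shifting the double bond into conjugation.

Step 4
Reactants: 4 methyl 2-methoxy-3-oxopentanoate; 8 (3E)-4-bromopent-3-enal
Product: 10 methyl (7E)-8-bromo-5-hydroxy-2-methoxy-4-methyl-3-oxonon-7-enoate (diastereomer mixture), via dilithium dianion of the keto ester 9 (not isolated)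
Conditions: 4 (1.2 equiv), LiN(i-Pr)2 (2.5 equiv), THF, −78 to 0 °C; then 8 (1.0 equiv), −78 °C; AcOH quench
Reagents that add atoms: none
Why: β-Keto ester dianion aldol addition in which the more reactive γ-carbon (the propanoyl CH) of 9 should add to the aldehyde at −78 °C faster than it enolises it, the three uncontrolled stereocentres being erased in steps 5 to 7.

Step 5
Reactants: 10 methyl (7E)-8-bromo-5-hydroxy-2-methoxy-4-methyl-3-oxonon-7-enoate
Product: 11 methyl (7E)-8-bromo-2-methoxy-4-methyl-3,5-dioxonon-7-enoate
Conditions: Dess–Martin periodinane (1.5 equiv), CH2Cl2, 0 °C to rt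
Reagents that add atoms: none
Why: Dess–Martin oxidation of the secondary β-hydroxy ketone to the 1,3-diketone is a standard entry to 3,5-dioxo esters and leaves the alkenyl bromide untouched.

Step 6
Reactants: 11 methyl (7E)-8-bromo-2-methoxy-4-methyl-3,5-dioxonon-7-enoate
Product: 12 6-[(2E)-3-bromobut-2-en-1-yl]-4-hydroxy-3-methoxy-5-methyl-2H-pyran-2-one
Conditions: DBU (2 equiv), toluene, rt to 60 °C; 1 M HCl work-up
Reagents that add atoms: none
Why: Base-mediated lactonisation of a 3,5-dioxo ester (6-exo-trig addition–elimination of the C5 enolate oxygen at the ester carbonyl with loss of methanol) should be driven by formation of the stabilised hydroxypyranone anion, which also keeps the C6–CH2 group from being deprotonated.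

Step 7
Reactants: 12 6-[(2E)-3-bromobut-2-en-1-yl]-4-hydroxy-3-methoxy-5-methyl-2H-pyran-2-one
Product: 14 6-[(2E)-3-bromobut-2-en-1-yl]-2,3-dimethoxy-5-methyl-4H-pyran-4-one, via 4-hydroxypyrylium triflate 13 (not isolated)
Conditions: MeOTf (1.3 equiv), CH2Cl2, 0 °C to rt; then aq NaHCO3
Reagents that add atoms: methyl trifluoromethanesulfonate, COS(=O)(=O)C(F)(F)F
Why: O-Methylation of the neutral 4-hydroxy-2-pyranone by a hard methylating agent should occur at its most basic site, the lactone carbonyl oxygen, to give pyrylium salt 13, whose deprotonation on bicarbonate work-up gives the 2-methoxy-4-pyranone rather than the 4-methoxy-2-pyranone.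

Step 8
Reactants: 15 9-bromononan-1-ol; 16 thioacetic acid
Product: 17 S-(9-bromononyl) ethanethioate
Conditions: PPh3, DIAD, THF, 0 °C
Reagents that add atoms: none
Why: Mitsunobu reaction in which the primary alcohol is activated as its alkoxyphosphonium salt and displaced by the acidic thioacetic acid, the primary bromide being inert at 0 °C.

Step 9
Reactants: 14 6-[(2E)-3-bromobut-2-en-1-yl]-2,3-dimethoxy-5-methyl-4H-pyran-4-one; 17 S-(9-bromononyl) ethanethioate
Product: 18 lehualide C
Conditions: NiBr2(MeOCH2CH2OMe) (10 mol %), 4,4'-di-tert-butyl-2,2'-bipyridine (10 mol %), Zn dust (2 equiv), NaI (0.25 equiv), DMA, 25 to 40 °C; 17 (1.5 equiv)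
Reagents that add atoms: none
Why: Zerovalent nickel bearing the bipyridine ligand should add oxidatively into the C(sp2)–Br bond of 14 with retention, while low-valent nickel abstracts the halogen of 17 (partly exchanged to the iodide by NaI) to give the primary C4' radical; this radical is captured by the alkenylnickel species, reductive elimination from the resulting trivalent nickel centre forms the C3'–C4' bond, and Zn returns nickel to the low-valent state. The closest known reaction type is the nickel-catalysed reductive cross-electrophile coupling of alkenyl bromides with primary alkyl bromides, which joins two electrophilic carbons without a preformed organometallic reagent. No ring is closed and no stereocentre is formed; the E geometry of C2'=C3' set in step 2 should be carried over because the alkenylnickel intermediate is configurationally stable and the new bond forms at the carbon that held bromine. The step needs cross-coupling over homo-coupling, which the two different activation modes (two-electron oxidative addition at the sp2 carbon, halogen-atom abstraction at the sp3 carbon) and the excess of 17 should secure. It also needs the S-acetyl group, the methoxy-bearing C2 of the pyranone ring and the doubly activated C1'H2 to stay untouched, which the absence of base and of any carbanionic reagent at or below 40 °C should ensure, since an S-alkyl thioacetate lacks the chelating activation that low-valent nickel needs to enter a C(acyl)–S bond at this temperature.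

**Compound list**

1 | methyl methoxyacetate | COCC(=O)OC | starting material
2 | propanoyl chloride | CCC(Cl)=O | starting material
3 | lithium enolate of methyl methoxyacetate | [Li+].COC=C([O-])OC | intermediate
4 | methyl 2-methoxy-3-oxopentanoate (racemic) | CCC(=O)C(OC)C(=O)OC | intermediate
5 | pent-3-yn-1-ol | CC#CCCO | starting material
6 | alkenylzirconocene alkoxide: (E)-alkenyl–Zr(C5H5)2Cl with the hydroxyl as its O–Zr(C5H5)2Cl alkoxide | C/C(=C\CCO[Zr](Cl)(C1C=CC=C1)C1C=CC=C1)[Zr](Cl)(C1C=CC=C1)C1C=CC=C1 | intermediate
7 | (3E)-4-bromopent-3-en-1-ol | C/C(Br)=C\CCO | intermediate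
8 | (3E)-4-bromopent-3-enal | C/C(Br)=C\CC=O | intermediate
9 | dilithium dianion (dienediolate) of methyl 2-methoxy-3-oxopentanoate | [Li+].[Li+].CC=C([O-])C(OC)=C([O-])OC | intermediate
10 | methyl (7E)-8-bromo-5-hydroxy-2-methoxy-4-methyl-3-oxonon-7-enoate (diastereomer mixture) | COC(=O)C(OC)C(=O)C(C)C(O)C/C=C(\C)Br | intermediate
11 | methyl (7E)-8-bromo-2-methoxy-4-methyl-3,5-dioxonon-7-enoate (stereoisomer and tautomer mixture) | COC(=O)C(OC)C(=O)C(C)C(=O)C/C=C(\C)Br | intermediate
12 | 6-[(2E)-3-bromobut-2-en-1-yl]-4-hydroxy-3-methoxy-5-methyl-2H-pyran-2-one | COc1c(O)c(C)c(C/C=C(\C)Br)oc1=O | intermediate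
13 | 6-[(2E)-3-bromobut-2-en-1-yl]-4-hydroxy-2,3-dimethoxy-5-methylpyrylium trifluoromethanesulfonate | COc1[o+]c(C/C=C(\C)Br)c(C)c(O)c1OC.[O-]S(=O)(=O)C(F)(F)F | intermediate
14 | 6-[(2E)-3-bromobut-2-en-1-yl]-2,3-dimethoxy-5-methyl-4H-pyran-4-one | COc1oc(C/C=C(\C)Br)c(C)c(=O)c1OC | intermediate
15 | 9-bromononan-1-ol | OCCCCCCCCCBr | starting material
16 | thioacetic acid | CC(=O)S | starting material
17 | S-(9-bromononyl) ethanethioate | CC(=O)SCCCCCCCCCBr | intermediate
18 | lehualide C, S-[(10E)-12-(5,6-dimethoxy-3-methyl-4-oxo-4H-pyran-2-yl)-10-methyldodec-10-en-1-yl] ethanethioate | COc1oc(C/C=C(\C)CCCCCCCCCSC(C)=O)c(C)c(=O)c1OC | target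

**Step count**

Total: 9 steps. Longest linear sequence: 7 steps (steps 2, 3, 4, 5, 6, 7 and 9, from pent-3-yn-1-ol).

**Steps most likely to fail**

Step 9. Homo-dimerisation of either bromide may outrun the cross-coupling, low-valent nickel may enter the C(acyl)–S bond or be poisoned by liberated thiolate, and the alkenylnickel intermediate may partly lose its E geometry. The fallback sets out from 14 and brings sulfur in last by a two-electron palladium coupling. 9-Bromonon-1-ene F1 would be hydroborated with 9-borabicyclo[3.3.1]nonane (THF, rt) to B-(9-bromononyl)-9-borabicyclo[3.3.1]nonane F2. F2 would be joined to 14 by B-alkyl Suzuki–Miyaura coupling (PdCl2(dppf), Cs2CO3, DMF/H2O, rt to 45 °C), with retention at the alkenyl carbon, to give 6-[(2E)-12-bromo-3-methyldodec-2-en-1-yl]-2,3-dimethoxy-5-methyl-4H-pyran-4-one F3. SN2 displacement of the primary bromide with KSC(O)CH3 in DMF at rt would then return to the route at 18.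

Step 4. Proton transfer from the β,γ-unsaturated aldehyde to the dianion may compete with addition, and the double bond of 8 may drift into conjugation before it reacts. The fallback sets out from 7 and works at the acid oxidation level. Oxidation of 7 with TEMPO (cat.) and PhI(OAc)2 in MeCN/H2O would give (3E)-4-bromopent-3-enoic acid F4. 1,1'-Carbonyldiimidazole in THF would convert F4 into 1-[(3E)-4-bromopent-3-enoyl]-1H-imidazole F5. C-Acylation of dianion 9 (made from 4 as in step 4, with one further equivalent of LiN(i-Pr)2 to take up the more acidic product) by F5 at −78 °C would give 11 directly, so the route is rejoined at 11 and steps 3 and 5 are not needed.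

Step 7. Methylation may take place at the C4 hydroxyl oxygen instead of the lactone carbonyl oxygen, giving the 2-pyranone isomer. The fallback sets out from 11 and avoids the hydroxypyranone: cyclodehydration of the 3,5-dioxo ester with PPh3 and CCl4 in THF keeps the ester methoxy group as the C2 methoxy of the ring and removes the ester carbonyl oxygen as phosphine oxide. It would return to the route at 14 and makes no new compound (F0).

**Further compounds**

F1 | step 9 | 9-bromonon-1-ene | C=CCCCCCCCBr
F2 | step 9 | B-(9-bromononyl)-9-borabicyclo[3.3.1]nonane | BrCCCCCCCCCB1C2CCCC1CCC2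
F3 | step 9 | 6-[(2E)-12-bromo-3-methyldodec-2-en-1-yl]-2,3-dimethoxy-5-methyl-4H-pyran-4-one | COc1oc(C/C=C(\C)CCCCCCCCCBr)c(C)c(=O)c1OC
F4 | step 4 | (3E)-4-bromopent-3-enoic acid | C/C(Br)=C\CC(=O)O
F5 | step 4 | 1-[(3E)-4-bromopent-3-enoyl]-1H-imidazole | C/C(Br)=C\CC(=O)n1ccnc1
F0 | step 7 | none | none
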